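**Plan**
1. Ring A of the target is numbered C1 (C=O), C2, C3 (C-ethyl), C4 (CHOH), C5, C6 (C-farnesyl); ring B is the oxirane on C5–C6. The ring B oxygen on C6 and the hydroxyl on C4 lie on the same face of ring A, which marks them as the two ends of an O–O bridge that once joined C3 and C6.
2. Retrosynthetic cuts, in order: the C2=C3 enone with C4–OH back to a C3–C4 oxirane (E1cB); the C5–O and C4–O bonds back to the O–O bond of a C3/C6 endoperoxide; the C3–O and C6–O bonds back to a cyclohexa-1,3-diene plus O2; the C6–CH2 bond back to a dienyl triflate plus a farnesyl stannane; the C1–O bond back to 4-ethylcyclohexanone.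
3. Forward: ring A is bought, C1 is oxygenated, the C3=C4–C5=C6 diene is built, the farnesyl chain is joined at C6, the 1,2-dioxane ring closes across C3 and C6, and ring B plus a transient C3–C4 oxirane arise from the peroxide.
4. Stereochemistry: the C1 oxygen (R) comes from L-proline catalysis and sends O2 to the opposite face, fixing C3 and C6. The peroxide oxygens are relayed on that face to C4 and C5, and C1 is then oxidised away. The E alkenes come with farnesyl bromide.

Key step: step 8

Assumption: the aminoxylation should fix the oxygenated carbon as R under catalyst control in both epimers at the ethyl-bearing carbon. The aminoxy ketone and the compounds that follow it up to the enone are drawn as the trans epimer expected to predominate; any cis epimer is carried along, because that carbon becomes sp2 in step 5.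

**Step 1**
Reactants: 1 4-ethylcyclohexanone; 2 nitrosobenzene
Product: 3 (2R,4S)-4-ethyl-2-[(phenylamino)oxy]cyclohexan-1-one
Conditions: L-proline (20 mol %), DMF, 0 °C, slow addition of 2 to 1
Reagents that add atoms: none
Why: Proline enamine catalysis (O-selective nitroso aldol, the alpha-aminoxylation) is well established for cyclohexanones; the enamine attacks the nitroso oxygen while the carboxylic acid holds the nitroso nitrogen, which selects one enantiotopic alpha-carbon and one face and should set C2 as R.

**Step 2**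
Reactants: 3 (2R,4S)-4-ethyl-2-[(phenylamino)oxy]cyclohexan-1-one
Product: 4 (2R,4S)-4-ethyl-2-hydroxycyclohexan-1-one
Conditions: H2 (1 atm), Pd/C, EtOAc, rt; crude product used at once
Reagents that add atoms: none
Why: Hydrogenolysis of the weak N–O bond should free the alpha-hydroxy ketone without touching the carbinol centre, at a stage where no alkene is present.

**Step 3**
Reactants: 4 (2R,4S)-4-ethyl-2-hydroxycyclohexan-1-one
Product: 5 (2R,4S)-2-[(tert-butyldimethylsilyl)oxy]-4-ethylcyclohexan-1-one
Conditions: t-BuMe2SiCl, imidazole, DMF, 0 °C → rt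
Reagents that add atoms: tert-butyldimethylsilyl chloride, CC(C)(C)[Si](C)(C)Cl
Why: Standard imidazole-mediated silylation of a secondary alcohol gives a robust, bulky ether that is needed later for face control, under conditions mild enough to leave the ketol centre intact.

**Step 4**
Reactants: 5 (2R,4S)-2-[(tert-butyldimethylsilyl)oxy]-4-ethylcyclohexan-1-one
Product: 7 (4R,6R)-6-[(tert-butyldimethylsilyl)oxy]-4-ethylcyclohex-2-en-1-one, via kinetic trimethylsilyl enol ether 6 (not isolated)
Conditions: LiN(i-Pr)2, Me3SiCl, THF, −78 °C; then Pd(OAc)2 (10 mol %), O2 (1 atm), DMSO, rt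
Reagents that add atoms: none
Why: Kinetic deprotonation of an alpha-silyloxy ketone occurs on the CH2 side, and Saegusa–Ito dehydrogenation of the trapped silyl enol ether (palladium enolate, beta-hydride elimination) should place the C=C away from the oxygenated carbon, whose configuration is not touched.

**Step 5**
Reactants: 7 (4R,6R)-6-[(tert-butyldimethylsilyl)oxy]-4-ethylcyclohex-2-en-1-one
Product: 8 (6R)-6-[(tert-butyldimethylsilyl)oxy]-4-ethylcyclohexa-1,3-dien-1-yl trifluoromethanesulfonate
Conditions: Tf2O, 2,6-di-tert-butyl-4-methylpyridine, CH2Cl2, 0 °C → rt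
Reagents that add atoms: trifluoromethanesulfonic anhydride, O=S(=O)(OS(=O)(=O)C(F)(F)F)C(F)(F)F
Why: Enol triflation of an enone with Tf2O and a hindered pyridine goes through the O-triflyl allyl cation, which should lose the gamma proton at the ethyl-bearing carbon to give the more substituted linear 1,3-dienyl triflate (as with steroidal 4-en-3-ones), so both epimers converge and, as no enolate is formed, the silyloxy-bearing centre cannot epimerise.

**Step 6**
Reactants: 9 (2E,6E)-farnesyl bromide
Product: 10 tributyl[(2E,6E)-3,7,11-trimethyldodeca-2,6,10-trien-1-yl]stannane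
Conditions: Bu3SnLi (from Bu3SnH and LiN(i-Pr)2, THF, 0 °C), then 9, −78 °C → 0 °C
Reagents that add atoms: tributyltin hydride, CCCC[SnH](CCCC)CCCC
Why: SN2 displacement of a primary allylic bromide by tributylstannyllithium is the standard route to prenyl-type stannanes and should keep both E geometries.

**Step 7**
Reactants: 8 (6R)-6-[(tert-butyldimethylsilyl)oxy]-4-ethylcyclohexa-1,3-dien-1-yl trifluoromethanesulfonate; 10 tributyl[(2E,6E)-3,7,11-trimethyldodeca-2,6,10-trien-1-yl]stannane
Product: 11 tert-butyl{[(1R)-5-ethyl-2-[(2E,6E)-3,7,11-trimethyldodeca-2,6,10-trien-1-yl]cyclohexa-2,4-dien-1-yl]oxy}dimethylsilane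
Conditions: Pd2(dba)3 (zerovalent palladium, 2.5 mol %), AsPh3, LiCl, NMP, rt → 40 °C; chromatography on Et3N-deactivated silica
Reagents that add atoms: none
Why: Stille coupling of an alkenyl triflate with an allylstannane (oxidative addition, chloride exchange, transmetallation, reductive elimination at the less hindered allyl terminus) should join C6 to the farnesyl CH2 with the linear E,E chain intact, under neutral conditions that the acid-sensitive silyloxy diene tolerates.

**Step 8**
Reactants: 11 tert-butyl{[(1R)-5-ethyl-2-[(2E,6E)-3,7,11-trimethyldodeca-2,6,10-trien-1-yl]cyclohexa-2,4-dien-1-yl]oxy}dimethylsilane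
Product: 12 tert-butyl{[(1R,4R,7R)-4-ethyl-1-[(2E,6E)-3,7,11-trimethyldodeca-2,6,10-trien-1-yl]-2,3-dioxabicyclo[2.2.2]oct-5-en-7-yl]oxy}dimethylsilane
Conditions: O2, 5,10,15,20-tetraphenylporphyrin (free base, 1 mol %), visible light, CH2Cl2, −78 °C, stopped at one equivalent of O2
Reagents that add atoms: dioxygen, O=O
Why: Singlet oxygen, formed by energy transfer from the excited porphyrin, adds as a two-electron dienophile across C3 and C6 of the s-cis diene in a concerted suprafacial [4+2] cycloaddition (hetero-Diels–Alder), making the C3–O and C6–O bonds together. The closest known case is the photooxygenation of 1-isopropyl-4-methylcyclohexa-1,3-diene to ascaridole, a 1,4-dialkylcyclohexadiene of the same substitution pattern. The one new ring, the 1,2-dioxane of the 2,3-dioxabicyclo[2.2.2]octene, closes by cycloaddition of both oxygen atoms onto diene termini that ring A holds cisoid, so the bridge is cis by necessity. The two new stereocentres C3 and C6 are set together by the C1 silyloxy group, which sits beside the C6 terminus and shields its own face, so oxygen should arrive anti to it (C3 R, C6 R). The step needs diene-over-alkene chemoselectivity; this rests on the cisoid 1,4-dialkyl diene reacting by [4+2] much faster than each trisubstituted farnesyl alkene reacts by the ene pathway, helped by −78 °C and by stopping at one equivalent of oxygen. The oxygen at C1 is kept as a silyl ether so that no hydrogen bond can draw singlet oxygen to the syn face.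

**Step 9**
Reactants: 12 tert-butyl{[(1R,4R,7R)-4-ethyl-1-[(2E,6E)-3,7,11-trimethyldodeca-2,6,10-trien-1-yl]-2,3-dioxabicyclo[2.2.2]oct-5-en-7-yl]oxy}dimethylsilane
Product: 13 tert-butyl{[(1S,2R,4R,5R,7R)-7-ethyl-4-[(2E,6E)-3,7,11-trimethyldodeca-2,6,10-trien-1-yl]-3,8-dioxatricyclo[5.1.0.0(2,4)]octan-5-yl]oxy}dimethylsilane (syn diepoxide, both oxiranes anti to the silyloxy group)
Conditions: Co(TPP) (divalent cobalt, 5 mol %), CH2Cl2, 0 °C, dark
Reagents that add atoms: none
Why: Co(TPP)-catalysed rearrangement of a bicyclic endoperoxide to the syn diepoxide: electron transfer from divalent cobalt cleaves the O–O bond and each oxygen closes onto its neighbouring alkene carbon (C6–O to C5, C3–O to C4) on the face the bridge occupied, so C4 and C5 are set by the peroxide configuration.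

**Step 10**
Reactants: 13 tert-butyl{[(1S,2R,4R,5R,7R)-7-ethyl-4-[(2E,6E)-3,7,11-trimethyldodeca-2,6,10-trien-1-yl]-3,8-dioxatricyclo[5.1.0.0(2,4)]octan-5-yl]oxy}dimethylsilane
Product: 14 (1S,2R,4S,5R,7R)-7-ethyl-4-[(2E,6E)-3,7,11-trimethyldodeca-2,6,10-trien-1-yl]-3,8-dioxatricyclo[5.1.0.0(2,4)]octan-5-ol
Conditions: Bu4NF, AcOH (1:1), THF, 0 °C → rt
Reagents that add atoms: none
Why: Fluoride cleavage of the silyl ether, buffered with acetic acid so that no free alkoxide can attack the neighbouring C5–C6 oxirane (Payne-type migration), should leave the oxiranes and the trisubstituted alkenes untouched.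

**Step 11**
Reactants: 14 (1S,2R,4S,5R,7R)-7-ethyl-4-[(2E,6E)-3,7,11-trimethyldodeca-2,6,10-trien-1-yl]-3,8-dioxatricyclo[5.1.0.0(2,4)]octan-5-ol
Product: 15 (1S,2R,4R,7R)-7-ethyl-4-[(2E,6E)-3,7,11-trimethyldodeca-2,6,10-trien-1-yl]-3,8-dioxatricyclo[5.1.0.0(2,4)]octan-5-one
Conditions: Dess–Martin periodinane, NaHCO3, CH2Cl2, 0 °C → rt; thiosulfate work-up
Reagents that add atoms: none
Why: Dess–Martin oxidation of the hindered secondary alcohol under bicarbonate buffer should give the C1 ketone without acid opening of the oxiranes, and it removes the C1 stereocentre once it has done its work.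

**Step 12**
Reactants: 15 (1S,2R,4R,7R)-7-ethyl-4-[(2E,6E)-3,7,11-trimethyldodeca-2,6,10-trien-1-yl]-3,8-dioxatricyclo[5.1.0.0(2,4)]octan-5-one
Product: 16 (1R,5R,6R)-4-ethyl-5-hydroxy-1-[(2E,6E)-3,7,11-trimethyldodeca-2,6,10-trien-1-yl]-7-oxabicyclo[4.1.0]hept-3-en-2-one (CID44566894)
Conditions: Et3N, CH2Cl2, 0 °C
Reagents that add atoms: none
Why: E1cB opening of a beta,gamma-epoxy ketone: deprotonation at C2, the only enolisable position, expels the C3 oxygen to give the C2=C3 enone and the C4 alkoxide, whose C4–O bond is never broken, so the hydroxyl keeps the face of ring B.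

**Compound list**
1 | 4-ethylcyclohexanone | CCC1CCC(=O)CC1 | starting material
2 | nitrosobenzene | O=Nc1ccccc1 | starting material
3 | (2R,4S)-4-ethyl-2-[(phenylamino)oxy]cyclohexan-1-one | O=C1CC[C@H](CC)C[C@H]1ONc1ccccc1 | intermediate
4 | (2R,4S)-4-ethyl-2-hydroxycyclohexan-1-one | O=C1CC[C@H](CC)C[C@H]1O | intermediate
5 | (2R,4S)-2-[(tert-butyldimethylsilyl)oxy]-4-ethylcyclohexan-1-one | O=C1CC[C@H](CC)C[C@H]1O[Si](C)(C)C(C)(C)C | intermediate
6 | tert-butyl{[(1R,5S)-5-ethyl-2-[(trimethylsilyl)oxy]cyclohex-2-en-1-yl]oxy}dimethylsilane | C[Si](C)(C)OC1=CC[C@H](CC)C[C@H]1O[Si](C)(C)C(C)(C)C | intermediate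
7 | (4R,6R)-6-[(tert-butyldimethylsilyl)oxy]-4-ethylcyclohex-2-en-1-one | O=C1C=C[C@H](CC)C[C@H]1O[Si](C)(C)C(C)(C)C | intermediate
8 | (6R)-6-[(tert-butyldimethylsilyl)oxy]-4-ethylcyclohexa-1,3-dien-1-yl trifluoromethanesulfonate | CCC1=CC=C(OS(=O)(=O)C(F)(F)F)[C@H](O[Si](C)(C)C(C)(C)C)C1 | intermediate
9 | (2E,6E)-farnesyl bromide | BrC/C=C(\C)CC/C=C(\C)CCC=C(C)C | starting material
10 | tributyl[(2E,6E)-3,7,11-trimethyldodeca-2,6,10-trien-1-yl]stannane | CCCC[Sn](CCCC)(CCCC)C/C=C(\C)CC/C=C(\C)CCC=C(C)C | intermediate
11 | tert-butyl{[(1R)-5-ethyl-2-[(2E,6E)-3,7,11-trimethyldodeca-2,6,10-trien-1-yl]cyclohexa-2,4-dien-1-yl]oxy}dimethylsilane | CCC1=CC=C(C/C=C(\C)CC/C=C(\C)CCC=C(C)C)[C@H](O[Si](C)(C)C(C)(C)C)C1 | intermediate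
12 | tert-butyl{[(1R,4R,7R)-4-ethyl-1-[(2E,6E)-3,7,11-trimethyldodeca-2,6,10-trien-1-yl]-2,3-dioxabicyclo[2.2.2]oct-5-en-7-yl]oxy}dimethylsilane | CC[C@@]12C=C[C@@](C/C=C(\C)CC/C=C(\C)CCC=C(C)C)(OO1)[C@H](O[Si](C)(C)C(C)(C)C)C2 | intermediate
13 | tert-butyl{[(1S,2R,4R,5R,7R)-7-ethyl-4-[(2E,6E)-3,7,11-trimethyldodeca-2,6,10-trien-1-yl]-3,8-dioxatricyclo[5.1.0.0(2,4)]octan-5-yl]oxy}dimethylsilane | CC[C@@]12C[C@@H](O[Si](C)(C)C(C)(C)C)[C@]3(C/C=C(\C)CC/C=C(\C)CCC=C(C)C)O[C@@H]3[C@@H]1O2 | intermediate
14 | (1S,2R,4S,5R,7R)-7-ethyl-4-[(2E,6E)-3,7,11-trimethyldodeca-2,6,10-trien-1-yl]-3,8-dioxatricyclo[5.1.0.0(2,4)]octan-5-ol | CC[C@@]12C[C@@H](O)[C@]3(C/C=C(\C)CC/C=C(\C)CCC=C(C)C)O[C@@H]3[C@@H]1O2 | intermediate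
15 | (1S,2R,4R,7R)-7-ethyl-4-[(2E,6E)-3,7,11-trimethyldodeca-2,6,10-trien-1-yl]-3,8-dioxatricyclo[5.1.0.0(2,4)]octan-5-one | CC[C@@]12CC(=O)[C@]3(C/C=C(\C)CC/C=C(\C)CCC=C(C)C)O[C@@H]3[C@@H]1O2 | intermediate
16 | (1R,5R,6R)-4-ethyl-5-hydroxy-1-[(2E,6E)-3,7,11-trimethyldodeca-2,6,10-trien-1-yl]-7-oxabicyclo[4.1.0]hept-3-en-2-one | CCC1=CC(=O)[C@]2(C/C=C(\C)CC/C=C(\C)CCC=C(C)C)O[C@@H]2[C@@H]1O | target

**Step count**
Total: 12 steps. Longest linear sequence: 11 steps (steps 1–5 and 7–12, from 4-ethylcyclohexanone); step 6 is a one-step side branch.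

**Steps most likely to fail**

1. Step 9, fragmentation during the peroxide rearrangement. The oxyl radical that develops on the C6 oxygen may undergo beta-scission toward the allylic farnesyl radical faster than it closes onto C5, so the side chain would be lost instead of ring B being formed. Fallback: setting out from endoperoxide 12, the silyl group is removed first (Bu4NF/AcOH, THF, 0 °C) to give hydroxy endoperoxide F1. F1 is then isomerised with RuCl2(PPh3)3 (divalent ruthenium, CH2Cl2, rt), a catalyst known to convert bicyclic endoperoxides into syn diepoxides through metal-bound oxygens rather than a free oxyl radical. This gives diepoxy alcohol 14 directly, and the route is rejoined there before step 11.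

2. Step 8, loss of chemoselectivity in the oxygenation. Singlet oxygen may also attack the three trisubstituted farnesyl alkenes by the ene pathway, or the diene may aromatise by loss of silanol, so that hydroperoxides and arene accompany the endoperoxide. Fallback: setting out from diene 11, ground-state oxygen is added by a radical-cation chain instead: catalytic (4-BrC6H4)3N SbCl6 with 2,6-di-tert-butylpyridine as proton scavenger, O2, CH2Cl2, −78 °C, dark. One-electron oxidation picks out the conjugated diene as the most easily oxidised pi system, its radical cation captures triplet oxygen at C3 and C6, and electron transfer from fresh diene carries the chain. No singlet oxygen is present, so the ene pathway is closed. The same endoperoxide 12 results and no new compound arises (F0).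

3. Step 7, scrambling in the allyl transfer. Transmetallation of the allylstannane may proceed with allylic transposition or E/Z isomerisation, or be slow enough for the dienyl partner to decompose. Fallback with reversed polarity: setting out from triflate 8, Miyaura borylation (B2pin2, PdCl2(PPh3)2, PPh3, KOPh, toluene, 50 °C) gives dienyl pinacol boronate F2. F2 is then joined to farnesyl bromide 9 by Suzuki–Miyaura coupling (Pd(PPh3)4, aqueous K3PO4, THF, rt → 50 °C). Here the farnesyl unit enters as a pi-allyl palladium electrophile, which couples at its unhindered terminus with E geometry retained. This returns to diene 11.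

**Further compounds**
F1 | step 9 | (1R,4R,7R)-4-ethyl-1-[(2E,6E)-3,7,11-trimethyldodeca-2,6,10-trien-1-yl]-2,3-dioxabicyclo[2.2.2]oct-5-en-7-ol | CC[C@@]12C=C[C@@](C/C=C(\C)CC/C=C(\C)CCC=C(C)C)(OO1)[C@H](O)C2
F0 | step 8 | none | none
F2 | step 7 | tert-butyl{[(1R)-5-ethyl-2-(4,4,5,5-tetramethyl-1,3,2-dioxaborolan-2-yl)cyclohexa-2,4-dien-1-yl]oxy}dimethylsilane | CCC1=CC=C(B2OC(C)(C)C(C)(C)O2)[C@H](O[Si](C)(C)C(C)(C)C)C1
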